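**Plan**
1. Retrosynthesis: the quinone is unmasked last from an 8-hydroxy-2H-chromene. The chain is cut at the sp2–sp3 bond between the exocyclic alkylidene carbon and its CH2 (B-alkyl Suzuki), giving iodomethylidene lactone 15 and chromene diene 28. In the lactone, the ring bonds C3–C4 and C5–C6 are cut together.
2. Enabling feature: the oxan-2-one ring holds two unsubstituted methylenes (C4, C5) between an sp2 α-carbon (C3), whose exocyclic vinyl H is cis to C4, and the carbinol carbon C6. This Z-alkene–CH2CH2–CH(O) array is what an alkyne, ethylene and an aldehyde give when joined on zirconocene: C4–C5 is the ethylene (from EtMgBr), C3 an alkyne carbon, C6 an aldehyde carbon.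
3. Forward, lactone fragment: three-component zirconacycle coupling, oxidation to the ketone, iododesilylation, CBS reduction, desilylation, oxidative lactonisation (the lactone ring closes last in this fragment).
4. Forward, chromene fragment and union: SNAr of (R)-linalool on an o-fluorobenzaldehyde, Wittig, SeO2 oxidation, ring-closing metathesis (pyran ring), Br to OH, Wittig; then B-alkyl Suzuki union and Fremy oxidation to the quinone.
5. Stereochemistry: chromene C2 comes from (R)-linalool, whose C–O bond is never broken. Lactone C6 comes from CBS reduction (the carbinol made in the key step is racemic and is erased, then reset). The exocyclic Z alkene comes from syn addition on zirconium, carried through retentive iododesilylation and cross-coupling. The chain E alkene comes from E-selective SeO2 oxidation of the linalool prenyl group.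

Key step: step 4

Assumption: commercial (R)-(−)-linalool of high enantiomeric purity is used; in the SMILES of zirconium species the cyclopentadienyl ligands are drawn as σ-bonded rings.

**Route**

Step 1
Reactants: 1 3-(trimethylsilyl)prop-2-yn-1-ol
Product: 2 tert-butyl(dimethyl){[3-(trimethylsilyl)prop-2-yn-1-yl]oxy}silane
Conditions: TBSCl, imidazole, CH2Cl2, 0 °C → rt
Reagents that add atoms: tert-butyldimethylsilyl chloride, CC(C)(C)[Si](C)(C)Cl
Why: Standard silylation of a primary alcohol masks the future lactone carbonyl carbon as an ether that is inert to organozirconium and Grignard reagents.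

Step 2
Reactants: 3 methyl 2-hydroxy-2-methylpropanoate
Product: 4 methyl 2-methyl-2-[(triethylsilyl)oxy]propanoate
Conditions: Et3SiOTf, 2,6-lutidine, CH2Cl2, 0 °C
Reagents that add atoms: triethylsilyl trifluoromethanesulfonate, CC[Si](CC)(CC)OS(=O)(=O)C(F)(F)F
Why: Silyl triflate with lutidine is the usual way to cap a hindered tertiary alcohol, and the ether should survive the organometallic, oxidation and borane steps that follow.

Step 3
Reactants: 4 methyl 2-methyl-2-[(triethylsilyl)oxy]propanoate
Product: 5 2-methyl-2-[(triethylsilyl)oxy]propanal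
Conditions: i-Bu2AlH (1.1 equiv), CH2Cl2, −78 °C; aq. KNaC4H4O6 (potassium sodium tartrate)
Reagents that add atoms: none
Why: Low-temperature DIBAL-H reduction of an α-alkoxy ester stops at the chelated hemiacetal aluminate and should release the non-enolisable aldehyde on work-up.

Step 4
Reactants: 2 tert-butyl(dimethyl){[3-(trimethylsilyl)prop-2-yn-1-yl]oxy}silane; 5 2-methyl-2-[(triethylsilyl)oxy]propanal
Product: 8 rac-(6Z)-6-({[tert-butyl(dimethyl)silyl]oxy}methyl)-2-methyl-2-[(triethylsilyl)oxy]-7-(trimethylsilyl)hept-6-en-3-ol, via zirconacyclopentene 6 (not isolated), via oxazirconacycloheptene 7 (not isolated)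
Conditions: Cp2ZrCl2 (1.1 equiv), EtMgBr (2.2 equiv), THF, −78 → 0 °C; 2, 0 °C; then 5, 0 °C → rt; 1 M HCl, 0 °C
Reagents that add atoms: ethylmagnesium bromide, CC[Mg]Br
Why: Cp2ZrEt2 loses ethane by β-hydrogen abstraction to give Cp2Zr(η2-C2H4) (divalent zirconium, a zirconacyclopropane), which couples oxidatively with alkyne 2 to zirconacyclopentene 6, the ethylene carbon bonding to the CH2OTBS-bearing alkyne carbon (first new bond) because silicon prefers the position α to zirconium; aldehyde 5 then inserts into the more nucleophilic Zr–C(sp3) bond (second new bond) to give the seven-membered oxazirconacycle 7, whose Zr–C(sp2) and Zr–O bonds are cleaved by acid with retention. The closest known reaction type is the Negishi–Takahashi formation of zirconacyclopentenes from Cp2ZrEt2 and alkynes followed by carbonyl insertion into the alkyl–zirconium bond, run as a one-flask alkyne–ethylene–aldehyde coupling. Both rings closed here are temporary metallacycles (five-membered by oxidative cyclisation at the metal, seven-membered by 1,2-insertion of C=O) and neither survives work-up; the lactone ring itself closes in step 9. The alkene geometry is fixed by the cis relationship of zirconium and the new CH2 in the metallacycle, so H ends cis to the ethano chain and SiMe3 cis to CH2OTBS; the new carbinol center forms without control (both partners are achiral) and is therefore erased in step 5 and set in step 7. The step needs regioselectivity (secured by the α-directing SiMe3 group), site selectivity between the two Zr–C bonds (the α-silyl alkenyl–Zr bond is hindered and less nucleophilic) and insertion faster than loss of ethylene from 6 (favoured by adding the non-enolisable aldehyde at 0 °C).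

Step 5
Reactants: 8 rac-(6Z)-6-({[tert-butyl(dimethyl)silyl]oxy}methyl)-2-methyl-2-[(triethylsilyl)oxy]-7-(trimethylsilyl)hept-6-en-3-ol
Product: 9 (6Z)-6-({[tert-butyl(dimethyl)silyl]oxy}methyl)-2-methyl-2-[(triethylsilyl)oxy]-7-(trimethylsilyl)hept-6-en-3-one
Conditions: Dess–Martin periodinane, NaHCO3, CH2Cl2, rt
Reagents that add atoms: none
Why: Dess–Martin oxidation removes the uncontrolled carbinol center under neutral conditions that leave the vinylsilane and both silyl ethers intact (any Oppenauer-type oxidation of the zirconium alkoxide by excess aldehyde in step 4 converges on the same ketone).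

Step 6
Reactants: 9 (6Z)-6-({[tert-butyl(dimethyl)silyl]oxy}methyl)-2-methyl-2-[(triethylsilyl)oxy]-7-(trimethylsilyl)hept-6-en-3-one
Product: 10 (6Z)-6-({[tert-butyl(dimethyl)silyl]oxy}methyl)-7-iodo-2-methyl-2-[(triethylsilyl)oxy]hept-6-en-3-one
Conditions: NIS, 2,6-lutidine, (CF3)2CHOH, 0 °C
Reagents that add atoms: N-iodosuccinimide, O=C1CCC(=O)N1I
Why: Electrophilic ipso-iododesilylation through a β-silyl cation in hexafluoroisopropanol should proceed with retention of alkene geometry, and it is run at the ketone stage so that no free hydroxyl can capture the cation.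

Step 7
Reactants: 10 (6Z)-6-({[tert-butyl(dimethyl)silyl]oxy}methyl)-7-iodo-2-methyl-2-[(triethylsilyl)oxy]hept-6-en-3-one
Product: 11 (3R,6Z)-6-({[tert-butyl(dimethyl)silyl]oxy}methyl)-7-iodo-2-methyl-2-[(triethylsilyl)oxy]hept-6-en-3-ol
Conditions: (S)-2-methyl-CBS-oxazaborolidine (0.2 equiv), BH3·SMe2, THF, −20 °C; MeOH
Reagents that add atoms: none
Why: In this Corey–Bakshi–Shibata reduction the oxazaborolidine–borane complex delivers hydride with the bulky α-silyloxy tert-alkyl group as the large substituent and the CH2 chain as the small one, the same sense as for pinacolone, which should give the R carbinol.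

Step 8
Reactants: 11 (3R,6Z)-6-({[tert-butyl(dimethyl)silyl]oxy}methyl)-7-iodo-2-methyl-2-[(triethylsilyl)oxy]hept-6-en-3-ol
Product: 12 (3R,6Z)-6-(hydroxymethyl)-7-iodo-2-methylhept-6-ene-2,3-diol
Conditions: HF·pyridine, pyridine, THF, 0 °C → rt
Reagents that add atoms: none
Why: Buffered fluoride desilylation cleaves both Si–O bonds without touching the vinyl iodide or the stereocenter.

Step 9
Reactants: 12 (3R,6Z)-6-(hydroxymethyl)-7-iodo-2-methylhept-6-ene-2,3-diol
Product: 15 (3Z,6R)-6-(2-hydroxypropan-2-yl)-3-(iodomethylidene)oxan-2-one, via hydroxy enal 13 (not isolated), via lactol 14 (not isolated)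
Conditions: TEMPO (0.2 equiv), PhI(OAc)2 (2.5 equiv), CH2Cl2, rt
Reagents that add atoms: none
Why: Oxoammonium oxidation is selective for the primary allylic alcohol, the aldehyde is captured by the secondary hydroxyl as the six-membered lactol and oxidised on to the lactone, while the tertiary alcohol, the C6 center and the alkene geometry are untouched.

Step 10
Reactants: 16 2-bromo-1-fluoro-4-methylbenzene
Product: 18 3-bromo-2-fluoro-5-methylbenzaldehyde, via aryllithium 17 (not isolated)
Conditions: LiN(i-Pr)2, THF, −78 °C; DMF; aq. NH4Cl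
Reagents that add atoms: N,N-dimethylformamide, CN(C)C=O
Why: Directed ortho-lithiation removes the only ring proton next to fluorine and formylation with DMF follows, as in the known preparation of 3-bromo-2-fluorobenzaldehyde.

Step 11
Reactants: 18 3-bromo-2-fluoro-5-methylbenzaldehyde; 19 (R)-(−)-linalool [(3R)-3,7-dimethylocta-1,6-dien-3-ol]
Product: 21 3-bromo-2-{[(3R)-3,7-dimethylocta-1,6-dien-3-yl]oxy}-5-methylbenzaldehyde, via potassium alkoxide 20 (not isolated)
Conditions: KH (1.05 equiv), THF, 0 °C; then 18, THF/DMF, 0 °C → rt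
Reagents that add atoms: none
Why: Nucleophilic aromatic substitution (addition–elimination through a Meisenheimer adduct) at the fluoride activated by the ortho formyl group forms the aryl ether without touching the C–O bond of linalool, so the R center is carried over; both ortho positions and the para position are blocked, so no Claisen rearrangement can follow.

Step 12
Reactants: 21 3-bromo-2-{[(3R)-3,7-dimethylocta-1,6-dien-3-yl]oxy}-5-methylbenzaldehyde
Product: 22 1-bromo-2-{[(3R)-3,7-dimethylocta-1,6-dien-3-yl]oxy}-3-ethenyl-5-methylbenzene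
Conditions: Ph3PCH3Br, KN(SiMe3)2, THF, 0 °C → rt
Reagents that add atoms: methyltriphenylphosphonium bromide, C[P+](c1ccccc1)(c1ccccc1)c1ccccc1.[Br-]
Why: Wittig methylenation of the aryl aldehyde installs the styrene needed for ring closure under basic conditions that the tertiary allyl aryl ether tolerates.

Step 13
Reactants: 22 1-bromo-2-{[(3R)-3,7-dimethylocta-1,6-dien-3-yl]oxy}-3-ethenyl-5-methylbenzene
Product: 24 (2E,6R)-6-(2-bromo-6-ethenyl-4-methylphenoxy)-2,6-dimethylocta-2,7-dienal, via allylic alcohol 23 (not isolated)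
Conditions: SeO2 (0.3 equiv), t-BuOOH, CH2Cl2, rt; then MnO2, CH2Cl2, rt
Reagents that add atoms: selenium dioxide, O=[Se]=O; tert-butyl hydroperoxide, CC(C)(C)OO
Why: Selenium dioxide allylic oxidation (ene reaction then [2,3]-sigmatropic shift) attacks the E-methyl group of the trisubstituted alkene, and MnO2 converges the alcohol/aldehyde mixture on the E-enal; the two vinyl groups carry no allylic hydrogens.

Step 14
Reactants: 24 (2E,6R)-6-(2-bromo-6-ethenyl-4-methylphenoxy)-2,6-dimethylocta-2,7-dienal
Product: 25 (2E)-5-[(2R)-8-bromo-2,6-dimethyl-2H-chromen-2-yl]-2-methylpent-2-enal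
Conditions: second-generation Grubbs catalyst RuCl2(=CHPh)(PCy3)(H2IMes) (5 mol%), CH2Cl2, 40 °C
Reagents that add atoms: none
Why: Ring-closing metathesis of the styrene and the vinyl group closes the six-membered pyran ring with loss of ethylene; the conjugated trisubstituted enal is a poor metathesis partner, which suppresses competing cyclopentene formation, and the quaternary center is not involved.

Step 15
Reactants: 25 (2E)-5-[(2R)-8-bromo-2,6-dimethyl-2H-chromen-2-yl]-2-methylpent-2-enal
Product: 27 (2E)-5-[(2R)-8-hydroxy-2,6-dimethyl-2H-chromen-2-yl]-2-methylpent-2-enal, via aryl boronate 26 (not isolated)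
Conditions: B2pin2, Pd2(dba)3 (2.5 mol%), XPhos, KOAc, 1,4-dioxane, 90 °C; then N-methylmorpholine N-oxide, THF, 50 °C
Reagents that add atoms: N-methylmorpholine N-oxide, C[N+]1([O-])CCOCC1
Why: Miyaura borylation of the aryl bromide followed by N-oxide oxidation (1,2-shift of the aryl group from boron to oxygen) gives the phenol without peroxide, and it is placed after ring closure so that the arylpalladium species has no pendant vinyl group for Heck cyclisation.

Step 16
Reactants: 27 (2E)-5-[(2R)-8-hydroxy-2,6-dimethyl-2H-chromen-2-yl]-2-methylpent-2-enal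
Product: 28 (2R)-2,6-dimethyl-2-[(3E)-4-methylhexa-3,5-dien-1-yl]-2H-chromen-8-ol
Conditions: Ph3PCH3Br (2.5 equiv), KN(SiMe3)2 (2.4 equiv), THF, −78 → 0 °C
Reagents that add atoms: methyltriphenylphosphonium bromide, C[P+](c1ccccc1)(c1ccccc1)c1ccccc1.[Br-]
Why: Wittig methylenation of the enal (one equivalent of ylide is spent on the phenol) gives the terminal diene and leaves the E trisubstituted alkene unchanged.

Step 17
Reactants: 28 (2R)-2,6-dimethyl-2-[(3E)-4-methylhexa-3,5-dien-1-yl]-2H-chromen-8-ol; 15 (3Z,6R)-6-(2-hydroxypropan-2-yl)-3-(iodomethylidene)oxan-2-one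
Product: 30 (3Z,6R)-3-{(4E)-7-[(2R)-8-hydroxy-2,6-dimethyl-2H-chromen-2-yl]-4-methylhept-4-en-1-ylidene}-6-(2-hydroxypropan-2-yl)oxan-2-one, via alkylborane 29 (not isolated)
Conditions: 9-BBN-H (2.3 equiv), THF, 0 °C → rt; then 15, Pd(dppf)Cl2 (5 mol%), AsPh3, aq. K3PO4, DMF, rt; mild acid work-up
Reagents that add atoms: none
Why: In this B-alkyl Suzuki–Miyaura coupling 9-BBN should hydroborate only the terminal monosubstituted alkene of the diene in the anti-Markovnikov sense (the phenol is borylated on oxygen and freed again on work-up), and the alkyl group couples with the β-iodo enoate under zerovalent palladium catalysis with retention of the Z geometry; the acid work-up re-closes any lactone opened by base.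

Step 18
Reactants: 30 (3Z,6R)-3-{(4E)-7-[(2R)-8-hydroxy-2,6-dimethyl-2H-chromen-2-yl]-4-methylhept-4-en-1-ylidene}-6-(2-hydroxypropan-2-yl)oxan-2-one
Product: 31 (2R)-2-{(3E)-7-[(3Z,6R)-6-(2-hydroxypropan-2-yl)-2-oxooxan-3-ylidene]-4-methylhept-3-en-1-yl}-2,6-dimethyl-2H-chromene-5,8-dione (target)
Conditions: (KSO3)2NO (Fremy's salt, 2.5 equiv), KH2PO4 buffer, acetone/H2O, 0 °C → rt
Reagents that add atoms: potassium nitrosodisulfonate, [K+].[K+].[O]N(S(=O)(=O)[O-])S(=O)(=O)[O-]
Why: In the Teuber oxidation the phenoxyl radical is captured by a second nitroxide at the free para position (C5) and collapses to the para-quinone, a radical process that should leave the alkenes, the lactone and both stereocenters alone.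

**Compound list**
1 | 3-(trimethylsilyl)prop-2-yn-1-ol | C[Si](C)(C)C#CCO | starting material
2 | tert-butyl(dimethyl){[3-(trimethylsilyl)prop-2-yn-1-yl]oxy}silane | C[Si](C)(C)C#CCO[Si](C)(C)C(C)(C)C | intermediate
3 | methyl 2-hydroxy-2-methylpropanoate | COC(=O)C(C)(C)O | starting material
4 | methyl 2-methyl-2-[(triethylsilyl)oxy]propanoate | COC(=O)C(C)(C)O[Si](CC)(CC)CC | intermediate
5 | 2-methyl-2-[(triethylsilyl)oxy]propanal | O=CC(C)(C)O[Si](CC)(CC)CC | intermediate
6 | 1,1-bis(cyclopentadienyl)-3-({[tert-butyl(dimethyl)silyl]oxy}methyl)-2-(trimethylsilyl)-1-zirconacyclopent-2-ene | C[Si](C)(C)C1=C(CO[Si](C)(C)C(C)(C)C)CC[Zr]1(C2C=CC=C2)C2C=CC=C2 | intermediate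
7 | seven-membered oxazirconacycle (Zr–O–CH[C(CH3)2OSiEt3]–CH2–CH2–C(CH2OTBS)=C(SiMe3)–Zr, two Cp on Zr) | C[Si](C)(C)C1=C(CO[Si](C)(C)C(C)(C)C)CCC(C(C)(C)O[Si](CC)(CC)CC)O[Zr]1(C2C=CC=C2)C2C=CC=C2 | intermediate
8 | rac-(6Z)-6-({[tert-butyl(dimethyl)silyl]oxy}methyl)-2-methyl-2-[(triethylsilyl)oxy]-7-(trimethylsilyl)hept-6-en-3-ol | C[Si](C)(C)/C=C(\CO[Si](C)(C)C(C)(C)C)CCC(O)C(C)(C)O[Si](CC)(CC)CC | intermediate
9 | (6Z)-6-({[tert-butyl(dimethyl)silyl]oxy}methyl)-2-methyl-2-[(triethylsilyl)oxy]-7-(trimethylsilyl)hept-6-en-3-one | C[Si](C)(C)/C=C(\CO[Si](C)(C)C(C)(C)C)CCC(=O)C(C)(C)O[Si](CC)(CC)CC | intermediate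
10 | (6Z)-6-({[tert-butyl(dimethyl)silyl]oxy}methyl)-7-iodo-2-methyl-2-[(triethylsilyl)oxy]hept-6-en-3-one | I/C=C(\CO[Si](C)(C)C(C)(C)C)CCC(=O)C(C)(C)O[Si](CC)(CC)CC | intermediate
11 | (3R,6Z)-6-({[tert-butyl(dimethyl)silyl]oxy}methyl)-7-iodo-2-methyl-2-[(triethylsilyl)oxy]hept-6-en-3-ol | I/C=C(\CO[Si](C)(C)C(C)(C)C)CC[C@@H](O)C(C)(C)O[Si](CC)(CC)CC | intermediate
12 | (3R,6Z)-6-(hydroxymethyl)-7-iodo-2-methylhept-6-ene-2,3-diol | I/C=C(\CO)CC[C@@H](O)C(C)(C)O | intermediate
13 | (2Z,5R)-5,6-dihydroxy-2-(iodomethylidene)-6-methylheptanal | I/C=C(\C=O)CC[C@@H](O)C(C)(C)O | intermediate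
14 | (3Z,6R)-6-(2-hydroxypropan-2-yl)-3-(iodomethylidene)oxan-2-ol (either configuration at C2) | I/C=C1/CC[C@H](C(C)(C)O)OC1O | intermediate
15 | (3Z,6R)-6-(2-hydroxypropan-2-yl)-3-(iodomethylidene)oxan-2-one | I/C=C1/CC[C@H](C(C)(C)O)OC1=O | intermediate
16 | 2-bromo-1-fluoro-4-methylbenzene | Cc1ccc(F)c(Br)c1 | starting material
17 | (3-bromo-2-fluoro-5-methylphenyl)lithium | Cc1cc(Br)c(F)c([Li])c1 | intermediate
18 | 3-bromo-2-fluoro-5-methylbenzaldehyde | Cc1cc(Br)c(F)c(C=O)c1 | intermediate
19 | (R)-(−)-linalool, (3R)-3,7-dimethylocta-1,6-dien-3-ol | CC(C)=CCC[C@@](C)(O)C=C | starting material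
20 | potassium (3R)-3,7-dimethylocta-1,6-dien-3-olate | CC(C)=CCC[C@@](C)([O-])C=C.[K+] | intermediate
21 | 3-bromo-2-{[(3R)-3,7-dimethylocta-1,6-dien-3-yl]oxy}-5-methylbenzaldehyde | CC(C)=CCC[C@@](C)(Oc1c(Br)cc(C)cc1C=O)C=C | intermediate
22 | 1-bromo-2-{[(3R)-3,7-dimethylocta-1,6-dien-3-yl]oxy}-3-ethenyl-5-methylbenzene | CC(C)=CCC[C@@](C)(Oc1c(Br)cc(C)cc1C=C)C=C | intermediate
23 | (2E,6R)-6-(2-bromo-6-ethenyl-4-methylphenoxy)-2,6-dimethylocta-2,7-dien-1-ol | OC/C(C)=C/CC[C@@](C)(Oc1c(Br)cc(C)cc1C=C)C=C | intermediate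
24 | (2E,6R)-6-(2-bromo-6-ethenyl-4-methylphenoxy)-2,6-dimethylocta-2,7-dienal | O=C/C(C)=C/CC[C@@](C)(Oc1c(Br)cc(C)cc1C=C)C=C | intermediate
25 | (2E)-5-[(2R)-8-bromo-2,6-dimethyl-2H-chromen-2-yl]-2-methylpent-2-enal | O=C/C(C)=C/CC[C@@]1(C)Oc2c(Br)cc(C)cc2C=C1 | intermediate
26 | (2E)-5-[(2R)-2,6-dimethyl-8-(4,4,5,5-tetramethyl-1,3,2-dioxaborolan-2-yl)-2H-chromen-2-yl]-2-methylpent-2-enal | O=C/C(C)=C/CC[C@@]1(C)Oc2c(B3OC(C)(C)C(C)(C)O3)cc(C)cc2C=C1 | intermediate
27 | (2E)-5-[(2R)-8-hydroxy-2,6-dimethyl-2H-chromen-2-yl]-2-methylpent-2-enal | O=C/C(C)=C/CC[C@@]1(C)Oc2c(O)cc(C)cc2C=C1 | intermediate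
28 | (2R)-2,6-dimethyl-2-[(3E)-4-methylhexa-3,5-dien-1-yl]-2H-chromen-8-ol | C=C/C(C)=C/CC[C@@]1(C)Oc2c(O)cc(C)cc2C=C1 | intermediate
29 | B-alkyl-9-BBN from hydroboration of the terminal alkene of 28, phenol oxygen also bound to a 9-BBN unit | B1(CC/C(C)=C/CC[C@@]2(C)Oc3c(OB4C5CCCC4CCC5)cc(C)cc3C=C2)C2CCCC1CCC2 | intermediate
30 | (3Z,6R)-3-{(4E)-7-[(2R)-8-hydroxy-2,6-dimethyl-2H-chromen-2-yl]-4-methylhept-4-en-1-ylidene}-6-(2-hydroxypropan-2-yl)oxan-2-one | O=C1O[C@@H](C(C)(C)O)CC/C1=C/CC/C(C)=C/CC[C@@]2(C)Oc3c(O)cc(C)cc3C=C2 | intermediate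
31 | (2R)-2-{(3E)-7-[(3Z,6R)-6-(2-hydroxypropan-2-yl)-2-oxooxan-3-ylidene]-4-methylhept-3-en-1-yl}-2,6-dimethyl-2H-chromene-5,8-dione | CC1=CC(=O)C2=C(C=C[C@@](C)(CC/C=C(\C)CC/C=C3/CC[C@H](C(C)(C)O)OC3=O)O2)C1=O | target

**Totals**
Total step count: 18. Longest linear sequence: 10 steps (steps 2, 3, 4, 5, 6, 7, 8, 9, 17, 18).

**Steps most likely to fail**

Step 4. Zirconacycle 6 may revert to the alkyne complex by loss of ethylene, so that the aldehyde couples directly with the alkyne, or insertion of the hindered aldehyde may be too slow and protonolysis returns the ethylated alkene. The fallback sets out from aldehyde 5 and alkyne 2 and rejoins the route at ketone 9. Vinylmagnesium bromide (THF, −78 °C) should add to 5 to give 4-methyl-4-[(triethylsilyl)oxy]pent-1-en-3-ol F1. Dess–Martin oxidation should give the enone 4-methyl-4-[(triethylsilyl)oxy]pent-1-en-3-one F2. Nickel-catalysed reductive enone–alkyne coupling of F2 with 2 (Ni(cod)2, PBu3, Et3B, MeOH/THF, 50 °C) should then give 9: oxidative cyclisation at zerovalent nickel places silicon next to the metal, the C–C bond forms at the CH2OTBS-bearing carbon, and hydrogen is delivered syn. The two bonds are then made in two separate operations.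

Step 11. Substitution at the hindered C–F bond by a tertiary alkoxide may be outrun by reversible carbonyl addition followed by Tishchenko-type redox consumption of the aldehyde. The fallback sets out from 18 and rejoins at 21. Hydrolysis of the fluoride (KOH, DMSO/H2O, 60 °C) should give 3-bromo-2-hydroxy-5-methylbenzaldehyde F3. Geraniol with ClCO2Me and pyridine gives (2E)-3,7-dimethylocta-2,6-dien-1-yl methyl carbonate F4. Palladium-catalysed asymmetric allylic etherification of F3 with F4 (Pd2(dba)3·CHCl3, Trost bis(2-diphenylphosphinobenzamide) ligand, CH2Cl2) should give the branched tertiary ether 21. The ligand enantiomer is chosen for the R ether, so the stereocenter then comes from the catalyst and not from linalool.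

Step 13. The allylic C–H oxidation may stall or over-oxidise, and the acidic selenium species may ionise the tertiary allyl aryl ether. The fallback sets out from 22 and rejoins at 25. Ring-closing metathesis is run first (second-generation Grubbs catalyst RuCl2(=CHPh)(PCy3)(H2IMes), CH2Cl2, 40 °C) to give (2R)-8-bromo-2,6-dimethyl-2-(4-methylpent-3-en-1-yl)-2H-chromene F5. Cross-metathesis of its prenyl terminus with methacrolein (second-generation Hoveyda–Grubbs catalyst RuCl2(=CH-C6H4-2-OiPr)(H2IMes), CH2Cl2, 40 °C) should then give the E-enal 25 with loss of 2-methylpropene.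

**Further compounds**
F1 | step 4 | 4-methyl-4-[(triethylsilyl)oxy]pent-1-en-3-ol | C=CC(O)C(C)(C)O[Si](CC)(CC)CC
F2 | step 4 | 4-methyl-4-[(triethylsilyl)oxy]pent-1-en-3-one | C=CC(=O)C(C)(C)O[Si](CC)(CC)CC
F3 | step 11 | 3-bromo-2-hydroxy-5-methylbenzaldehyde | Cc1cc(Br)c(O)c(C=O)c1
F4 | step 11 | (2E)-3,7-dimethylocta-2,6-dien-1-yl methyl carbonate | COC(=O)OC/C=C(\C)CCC=C(C)C
F5 | step 13 | (2R)-8-bromo-2,6-dimethyl-2-(4-methylpent-3-en-1-yl)-2H-chromene | CC(C)=CCC[C@@]1(C)Oc2c(Br)cc(C)cc2C=C1
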